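2.00 moles of E stand against each mole of Q in this flask. I call this ratio the reserve w, the E charged per Q charged, and I write the balance of Q, in this flask the limiting reagent, charged in the smaller amount.

the same everywhere: Q 0.0050 M
- teal: E 10 mM; X 12 µM; run made earlier
- violet: E 10 mM; X 19 µM; run made earlier
- flask: E 10.0 mM; X 25 µM; time 20 min

- teal (time / min: Q / %, D / %, L / %): 1.00: 80, 14, 8; 3.00: 41, 40, 19; 6.00: 9, 57, 31; 8.00: 4, 63, 36; 12.0: 0, 63, 36
- violet (time / min: Q / %, D / %, L / %): 1.00: 67, 26, 4; 3.00: 21, 53, 25; 6.00: 0, 61, 34; 8.00: 0, 63, 36; 12.0: 0, 59, 37

(readings scatter by 1.5 percentage points)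

1. at 20 min, what has stopped the reaction, if anything has (no working catalyst is left / E has run out first / all of Q has reacted / forward and back rates have come level / it is still moving)
2. how much of the Q has reacted by 20 min
3. how much D there is at 20 min, in percent of the Q charged
4. how much L there is at 20 min, in percent of the Q charged

- the reaction counts as stopped when no species that holds the Q changes by six tenths of a point or more over the second half of the time

1. The charges. No run reads E, so I assume that one E is spent per Q reacted. On that assumption, and counting the E held by the catalyst as negligible, a run that goes on until its limiting reagent is used up leaves a share of Q of one minus w when w is below one, and nil when w is above one. Teal and violet have this flask's reserve, and at 12.0 min they read Q 0 % and 0 %, with D plus L at 99.0 % and 96.0 %, each reading scattering by 1.5 percentage points. So I expect this flask to use up Q and keep 50.0 % of its E.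

2. The catalyst. By hand, more X should speed the run without entering the balance, since X is charged in far less than Q. From 12 µM to 19 µM, Q at 3.00 min falls from 41 % to 21 %, yet D at 8.00 min reads 63 % and 63 %. So I expect 25 µM to reach the same end sooner.

3. The time. By hand, extra time should add little after Q has reacted. Teal reads D 63 % and L 36 % at 8.00 min, and D 63 % and L 36 % at 12.0 min. So at 20 min I commit to D near 63 % and L near 36 % in this flask.

4. The forecast gives all of Q has reacted, with 100 % reacted, D 62 % (59 % to 64 %) and L 36 % (34.5 % to 38 %). Its ground is “E is in twofold excess, and neither run stalled with Q left”.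

5. This flask ends thus: all of Q has reacted, with 100 % reacted, D 62.9 % and L 37.1 %.

    G ⇌ Z (K = 2.90, k = 3.10 /s)
    Q + J ⇌ G (K = 760 /M, k = 1700 /M/s)
    E + X → J (k = 30000 /M/s)
    D ⇌ L (K = 0.590, k = 0.0150 /s)
    Z → X + D (k = 12.0 /s)

With w at 2.00, this flask keeps 50 % of its E at 20.0 min. A neighbour flask charged with 0.013 M of Q has a reserve of 0.769, lower than this flask's, so the balance leaves 23.1 % of its Q. That neighbour flask stands at 23.1 % of Q, with E at 0 %, at 20.0 min.

All runs were computed for substances that don't exist; noise was put on by code.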